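**Retrosynthetic overview**
1. Target 33 ← global desilylation of 32 ← Yamaguchi esterification of the 8-hydroxy α-methylene lactone 26 with the protected 4-hydroxytiglic acid 30; the exo-methylene comes from a Mannich/elimination sequence on the saturated lactone.
2. Ten-membered ring (formed last) ← ring-closing metathesis at C1=C10 of diene 19; the C8 carbinol ← reagent-controlled methallylboration of aldehyde 18.
3. γ-Lactone (second ring) and the C6–C7 bond ← intermolecular Evans syn-aldol/lactonisation between succinyl imide 13 and epoxy aldehyde 9 (the fragment union).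
4. Epoxide (first ring) ← Sharpless epoxidation of Z-allylic alcohol 7 ← syn-carbocupration of ynoate 4.
5. Ring order: epoxide → γ-lactone → cyclodecene.

Assumption: locants C1–C15 follow germacrane numbering (ring C1–C10; lactone carbons C11–C13, C12 the carbonyl; C14 the methyl on C10; C15 the CH2O on C4). TBS = tert-butyldimethylsilyl, TES = triethylsilyl. Commercial reagent solutions (Grignard reagents, n-BuLi, Bu2BOTf, (+)-Ipc2BOMe) are reagents and carry no compound number.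

**Step 1**
Reactants: 1 prop-2-yn-1-ol
Product: 2 tert-butyldimethyl(prop-2-yn-1-yloxy)silane
Conditions: TBSCl, imidazole, CH2Cl2, 0 °C → rt
Reagents that add atoms: tert-butyldimethylsilyl chloride, CC(C)(C)[Si](C)(C)Cl
Why: Standard silyl ether formation on a primary alcohol; no stereocentre.

**Step 2**
Reactants: 2 tert-butyldimethyl(prop-2-yn-1-yloxy)silane
Product: 4 ethyl 4-[(tert-butyldimethylsilyl)oxy]but-2-ynoate, via lithium acetylide 3 (not isolated)
Conditions: n-BuLi, THF, −78 °C; ClCO2Et, −78 → 0 °C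
Reagents that add atoms: ethyl chloroformate, CCOC(=O)Cl
Why: Deprotonation of the terminal alkyne and acylation of the acetylide with the chloroformate gives the ynoate.

**Step 3**
Reactants: 4 ethyl 4-[(tert-butyldimethylsilyl)oxy]but-2-ynoate
Product: 6 ethyl (2Z)-3-{[(tert-butyldimethylsilyl)oxy]methyl}hepta-2,6-dienoate, via alkenylcopper adduct 5 (not isolated)
Conditions: but-3-enylmagnesium bromide (1.3 equiv), CuI (1.3 equiv), THF, −40 °C; add 4, −78 °C, 1 h; sat. aq NH4Cl at −78 °C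
Reagents that add atoms: but-3-enylmagnesium bromide, C=CCC[Mg]Br
Why: Syn carbocupration (organocopper conjugate addition to the ynoate) with protonation at −78 °C places the butenyl group cis to H, so the ester and CH2OTBS end up cis (2Z).

**Step 4**
Reactants: 6 ethyl (2Z)-3-{[(tert-butyldimethylsilyl)oxy]methyl}hepta-2,6-dienoate
Product: 7 (2Z)-3-{[(tert-butyldimethylsilyl)oxy]methyl}hepta-2,6-dien-1-ol
Conditions: i-Bu2AlH (2.5 equiv), CH2Cl2, −78 °C; aq potassium sodium tartrate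
Reagents that add atoms: none
Why: 1,2-Reduction of the enoate by the aluminium hydride gives the allylic alcohol without touching the olefin geometry or the silyl ether.

**Step 5**
Reactants: 7 (2Z)-3-{[(tert-butyldimethylsilyl)oxy]methyl}hepta-2,6-dien-1-ol
Product: 8 [(2R,3S)-3-(but-3-en-1-yl)-3-{[(tert-butyldimethylsilyl)oxy]methyl}oxiran-2-yl]methanol
Conditions: Ti(OiPr)4 (10 mol%), diethyl (2S,3S)-tartrate [(−)-DET] (12 mol%), t-BuOOH (2 equiv), 4 Å molecular sieves, CH2Cl2, −20 °C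
Reagents that add atoms: tert-butyl hydroperoxide, CC(C)(C)OO
Why: Katsuki–Sharpless asymmetric epoxidation of a 3,3-disubstituted allylic alcohol, in which the (2S,3S)-tartrate delivers oxygen to the face that makes oxirane C2 R (C5) and, by cis addition to the Z-olefin, oxirane C3 S (C4), while the isolated terminal alkene is inert.

**Step 6**
Reactants: 8 [(2R,3S)-3-(but-3-en-1-yl)-3-{[(tert-butyldimethylsilyl)oxy]methyl}oxiran-2-yl]methanol
Product: 9 (2S,3S)-3-(but-3-en-1-yl)-3-{[(tert-butyldimethylsilyl)oxy]methyl}oxirane-2-carbaldehyde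
Conditions: PhI(OAc)2 (1.1 equiv), TEMPO (10 mol%), CH2Cl2, rt; used crude
Reagents that add atoms: none
Why: Oxoammonium (TEMPO) oxidation of the primary alcohol stops at the aldehyde and leaves the epoxide intact (the descriptor at the CHO-bearing carbon changes from R to S by priority only).

**Step 7**
Reactants: 10 (4S)-4-benzyl-1,3-oxazolidin-2-one; 11 methyl 4-chloro-4-oxobutanoate
Product: 13 methyl 4-[(4S)-4-benzyl-2-oxo-1,3-oxazolidin-3-yl]-4-oxobutanoate, via N-lithio oxazolidinone 12 (not isolated)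
Conditions: n-BuLi, THF, −78 °C; then 11, −78 → 0 °C
Reagents that add atoms: none
Why: N-Acylation of the lithiated Evans auxiliary with the acid chloride; the auxiliary stereocentre is untouched.

**Step 8** (fragment union)
Reactants: 13 methyl 4-[(4S)-4-benzyl-2-oxo-1,3-oxazolidin-3-yl]-4-oxobutanoate; 9 (2S,3S)-3-(but-3-en-1-yl)-3-{[(tert-butyldimethylsilyl)oxy]methyl}oxirane-2-carbaldehyde
Product: 16 (4S)-4-benzyl-3-{[(2S,3S)-2-[(2R,3S)-3-(but-3-en-1-yl)-3-{[(tert-butyldimethylsilyl)oxy]methyl}oxiran-2-yl]-5-oxooxolan-3-yl]carbonyl}-1,3-oxazolidin-2-one, via boron enolate 14 (not isolated), via aldol adduct 15 (not isolated)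
Conditions: 13 (1.2 equiv), Bu2BOTf (1.15 equiv), i-Pr2NEt (1.5 equiv), CH2Cl2, 0 °C; 9, −78 → 0 °C; pH 7 NaH2PO4/Na2HPO4 buffer, MeOH, 30% H2O2, 0 °C; then PPTS (10 mol%), CH2Cl2, rt
Reagents that add atoms: none
Why: Intermolecular Evans syn-aldol through the Z-boron enolate and a Zimmerman–Traxler chair, in which the (S)-benzyl auxiliary sets C7 (S) and C6 (S) under reagent control, after which the syn γ-hydroxy methyl ester lactonises to the trans-disubstituted γ-lactone.

**Step 9**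
Reactants: 16 lactone imide (name as in step 8)
Product: 17 S-ethyl (2S,3S)-2-[(2R,3S)-3-(but-3-en-1-yl)-3-{[(tert-butyldimethylsilyl)oxy]methyl}oxiran-2-yl]-5-oxooxolane-3-carbothioate
Conditions: EtSH (3 equiv), n-BuLi (1.2 equiv), THF, −78 → 0 °C; sat. aq NH4Cl
Reagents that add atoms: ethanethiol, CCS
Why: Thiolate transacylation of the exocyclic imide carbonyl releases the auxiliary, while the soft thiolate leaves the hindered trisubstituted epoxide alone at 0 °C.

**Step 10**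
Reactants: 17 thioester (name as in step 9)
Product: 18 (2S,3S)-2-[(2R,3S)-3-(but-3-en-1-yl)-3-{[(tert-butyldimethylsilyl)oxy]methyl}oxiran-2-yl]-5-oxooxolane-3-carbaldehyde
Conditions: Et3SiH (3 equiv), Pd/CaCO3 poisoned with Pb(OAc)2 (10 mol% Pd), acetone, rt; used at once
Reagents that add atoms: none
Why: Fukuyama reduction of the thioester stops at the aldehyde, the poisoned catalyst spares the terminal alkene, and the trans arrangement at C7 is the thermodynamic one.

**Step 11**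
Reactants: 18 aldehyde (name as in step 10)
Product: 19 (4R,5S)-5-[(2R,3S)-3-(but-3-en-1-yl)-3-{[(tert-butyldimethylsilyl)oxy]methyl}oxiran-2-yl]-4-[(1R)-1-hydroxy-3-methylbut-3-en-1-yl]oxolan-2-one
Conditions: 2-methylallylmagnesium chloride, (+)-Ipc2BOMe [the enantiomer made from (−)-α-pinene], Et2O, 0 °C → rt; 18, −78 °C; then pH 7 NaH2PO4/Na2HPO4 buffer, 30% H2O2, MeOH, 0 °C → rt
Reagents that add atoms: 2-methylallylmagnesium chloride, CC(=C)C[Mg]Cl
Why: Brown asymmetric methallylboration (carbonyl allylation through a closed chair transition state), in which the (−)-α-pinene-derived borane adds to the Re face of the aldehyde and sets C8 as R under reagent control.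

**Step 12**
Reactants: 19 diene alcohol (name as in step 11)
Product: 20 (1(10)Z,4S,5R,6S,7R,8R)-15-[(tert-butyldimethylsilyl)oxy]-4,5-epoxy-8-hydroxygermacr-1(10)-en-12,6-olide
Conditions: second-generation Grubbs catalyst (10 mol%), 1,4-benzoquinone (20 mol%), toluene (1 mM), 80 °C
Reagents that add atoms: none
Why: Ring-closing olefin metathesis starts at the monosubstituted C1 alkene and closes onto the isopropenyl group with loss of ethene, and the ten-membered ring is expected to take the less strained cis (1(10)Z) trisubstituted olefin.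

**Step 13**
Reactants: 20 macrocyclic alcohol (name as in step 12)
Product: 21 (1(10)Z,4S,5R,6S,7S,8R)-15-[(tert-butyldimethylsilyl)oxy]-4,5-epoxy-8-[(triethylsilyl)oxy]germacr-1(10)-en-12,6-olide
Conditions: Et3SiCl, imidazole, DMAP (cat.), DMF, 0 °C → rt
Reagents that add atoms: chlorotriethylsilane, CC[Si](CC)(CC)Cl
Why: Silylation of the only free hydroxyl under non-Lewis-acidic conditions (the C7 descriptor changes by priority only).

**Step 14**
Reactants: 21 bis-silyl lactone (name as in step 13)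
Product: 23 (1(10)Z,4S,5R,6S,7S,8R,11R)-13-(dimethylamino)-15-[(tert-butyldimethylsilyl)oxy]-4,5-epoxy-8-[(triethylsilyl)oxy]germacr-1(10)-en-12,6-olide, via lithium enolate 22 (not isolated)
Conditions: LiN(i-Pr)2 (1.3 equiv), THF, −78 °C; dimethyl(methylidene)ammonium iodide (3 equiv), −78 → 0 °C
Reagents that add atoms: dimethyl(methylidene)ammonium iodide, C=[N+](C)C.[I-]
Why: Mannich reaction of the kinetic lactone enolate with the iminium salt; the new C11 centre (drawn 11R, attack anti to the C7 substituent) is destroyed in step 15, so either epimer serves.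

**Step 15**
Reactants: 23 Mannich base (name as in step 14)
Product: 25 (1(10)Z,4S,5R,6S,7S,8R)-15-[(tert-butyldimethylsilyl)oxy]-4,5-epoxy-8-[(triethylsilyl)oxy]germacra-1(10),11(13)-dien-12,6-olide, via ammonium iodide 24 (not isolated)
Conditions: MeI (excess), MeOH, rt; evaporate; sat. aq NaHCO3, CH2Cl2, rt
Reagents that add atoms: none
Why: Exhaustive N-methylation followed by E1cB (Hofmann-type) loss of trimethylamine gives the α-methylene lactone under conditions mild enough for the epoxide.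

**Step 16**
Reactants: 25 α-methylene lactone (name as in step 15)
Product: 26 (1(10)Z,4S,5R,6S,7R,8R)-15-[(tert-butyldimethylsilyl)oxy]-4,5-epoxy-8-hydroxygermacra-1(10),11(13)-dien-12,6-olide
Conditions: HF·pyridine, pyridine, THF, 0 °C
Reagents that add atoms: none
Why: Buffered fluoride cleaves the labile secondary TES ether much faster than the neopentyl-type primary TBS ether and is too weakly acidic to trigger transannular epoxide opening.

**Step 17**
Reactants: 27 2-[(tert-butyldimethylsilyl)oxy]acetaldehyde; 28 ethyl 2-(triphenyl-λ5-phosphanylidene)propanoate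
Product: 29 ethyl (2E)-4-[(tert-butyldimethylsilyl)oxy]-2-methylbut-2-enoate
Conditions: CH2Cl2, 40 °C
Reagents that add atoms: none
Why: Wittig reaction of a stabilised α-methyl ylide with an aldehyde gives the E-trisubstituted enoate with high selectivity.

**Step 18**
Reactants: 29 ethyl (2E)-4-[(tert-butyldimethylsilyl)oxy]-2-methylbut-2-enoate
Product: 30 (2E)-4-[(tert-butyldimethylsilyl)oxy]-2-methylbut-2-enoic acid
Conditions: LiOH, THF/MeOH/H2O, rt; then dilute aq HCl to pH 4, 0 °C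
Reagents that add atoms: lithium hydroxide, [Li+].[OH-]
Why: Saponification of the ethyl ester; the primary TBS ether and the E geometry survive.

**Step 19**
Reactants: 30 (2E)-4-[(tert-butyldimethylsilyl)oxy]-2-methylbut-2-enoic acid; 26 8-hydroxy α-methylene lactone (name as in step 16)
Product: 32 (1(10)Z,4S,5R,6S,7R,8R)-15-[(tert-butyldimethylsilyl)oxy]-4,5-epoxy-12-oxo-germacra-1(10),11(13)-dien-12,6-olid-8-yl (2E)-4-[(tert-butyldimethylsilyl)oxy]-2-methylbut-2-enoate, via mixed anhydride 31 (not isolated)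
Conditions: 2,4,6-trichlorobenzoyl chloride, Et3N, toluene, rt; then 26, DMAP, toluene, rt
Reagents that add atoms: none
Why: Yamaguchi esterification acylates the hindered secondary C8 hydroxyl with retention at C8 and without isomerising the enoate or adding to the α-methylene lactone.

**Step 20**
Reactants: 32 bis-TBS ester (name as in step 19)
Product: 33 target, (1(10)Z,4S,5R,6S,7R,8R)-4,5-epoxy-15-hydroxy-12-oxo-germacra-1(10),11(13)-dien-12,6-olid-8-yl (2E)-4-hydroxy-2-methylbut-2-enoate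
Conditions: HF·pyridine, pyridine, THF, 0 °C → rt
Reagents that add atoms: none
Why: Buffered fluoride desilylation frees both primary alcohols without harming the epoxide, the α-methylene lactone or the enoate ester.

**Compound list**
1 | prop-2-yn-1-ol | C#CCO | starting material
2 | tert-butyldimethyl(prop-2-yn-1-yloxy)silane | C#CCO[Si](C)(C)C(C)(C)C | intermediate
3 | lithium 3-[(tert-butyldimethylsilyl)oxy]prop-1-yn-1-ide (lithium acetylide) | [Li]C#CCO[Si](C)(C)C(C)(C)C | intermediate (not isolated)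
4 | ethyl 4-[(tert-butyldimethylsilyl)oxy]but-2-ynoate | CCOC(=O)C#CCO[Si](C)(C)C(C)(C)C | intermediate
5 | ethyl (2E)-2-cuprio-3-{[(tert-butyldimethylsilyl)oxy]methyl}hepta-2,6-dienoate (alkenylcopper adduct, Cu cis to the butenyl group) | CCOC(=O)/C([Cu])=C(/CCC=C)CO[Si](C)(C)C(C)(C)C | intermediate (not isolated)
6 | ethyl (2Z)-3-{[(tert-butyldimethylsilyl)oxy]methyl}hepta-2,6-dienoate | CCOC(=O)/C=C(/CCC=C)CO[Si](C)(C)C(C)(C)C | intermediate
7 | (2Z)-3-{[(tert-butyldimethylsilyl)oxy]methyl}hepta-2,6-dien-1-ol | OC/C=C(/CCC=C)CO[Si](C)(C)C(C)(C)C | intermediate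
8 | [(2R,3S)-3-(but-3-en-1-yl)-3-{[(tert-butyldimethylsilyl)oxy]methyl}oxiran-2-yl]methanol | C=CCC[C@@]1(CO[Si](C)(C)C(C)(C)C)O[C@@H]1CO | intermediate
9 | (2S,3S)-3-(but-3-en-1-yl)-3-{[(tert-butyldimethylsilyl)oxy]methyl}oxirane-2-carbaldehyde | C=CCC[C@@]1(CO[Si](C)(C)C(C)(C)C)O[C@@H]1C=O | intermediate
10 | (4S)-4-benzyl-1,3-oxazolidin-2-one | O=C1N[C@@H](Cc2ccccc2)CO1 | starting material
11 | methyl 4-chloro-4-oxobutanoate | COC(=O)CCC(=O)Cl | starting material
12 | lithium salt of 10 (N-lithio oxazolidinone) | [Li]N1[C@@H](Cc2ccccc2)COC1=O | intermediate (not isolated)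
13 | methyl 4-[(4S)-4-benzyl-2-oxo-1,3-oxazolidin-3-yl]-4-oxobutanoate | COC(=O)CCC(=O)N1[C@@H](Cc2ccccc2)COC1=O | intermediate
14 | dibutylboron (Z)-enolate of 13 | COC(=O)C/C=C(\OB(CCCC)CCCC)N1[C@@H](Cc2ccccc2)COC1=O | intermediate (not isolated)
15 | methyl (3S,4S)-3-{[(4S)-4-benzyl-2-oxo-1,3-oxazolidin-3-yl]carbonyl}-4-[(2R,3S)-3-(but-3-en-1-yl)-3-{[(tert-butyldimethylsilyl)oxy]methyl}oxiran-2-yl]-4-hydroxybutanoate (syn aldol adduct) | COC(=O)C[C@H](C(=O)N4[C@@H](Cc2ccccc2)COC4=O)[C@H](O)[C@H]3O[C@]3(CO[Si](C)(C)C(C)(C)C)CCC=C | intermediate (not isolated)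
16 | (4S)-4-benzyl-3-{[(2S,3S)-2-[(2R,3S)-3-(but-3-en-1-yl)-3-{[(tert-butyldimethylsilyl)oxy]methyl}oxiran-2-yl]-5-oxooxolan-3-yl]carbonyl}-1,3-oxazolidin-2-one | C1C(=O)O[C@H]([C@H]3O[C@]3(CO[Si](C)(C)C(C)(C)C)CCC=C)[C@H]1C(=O)N4[C@@H](Cc2ccccc2)COC4=O | intermediate
17 | S-ethyl (2S,3S)-2-[(2R,3S)-3-(but-3-en-1-yl)-3-{[(tert-butyldimethylsilyl)oxy]methyl}oxiran-2-yl]-5-oxooxolane-3-carbothioate | C1C(=O)O[C@H]([C@H]3O[C@]3(CO[Si](C)(C)C(C)(C)C)CCC=C)[C@H]1C(=O)SCC | intermediate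
18 | (2S,3S)-2-[(2R,3S)-3-(but-3-en-1-yl)-3-{[(tert-butyldimethylsilyl)oxy]methyl}oxiran-2-yl]-5-oxooxolane-3-carbaldehyde | C1C(=O)O[C@H]([C@H]3O[C@]3(CO[Si](C)(C)C(C)(C)C)CCC=C)[C@H]1C=O | intermediate
19 | (4R,5S)-5-[(2R,3S)-3-(but-3-en-1-yl)-3-{[(tert-butyldimethylsilyl)oxy]methyl}oxiran-2-yl]-4-[(1R)-1-hydroxy-3-methylbut-3-en-1-yl]oxolan-2-one | C1C(=O)O[C@H]([C@H]3O[C@]3(CO[Si](C)(C)C(C)(C)C)CCC=C)[C@H]1[C@H](O)CC(C)=C | intermediate
20 | (1(10)Z,4S,5R,6S,7R,8R)-15-[(tert-butyldimethylsilyl)oxy]-4,5-epoxy-8-hydroxygermacr-1(10)-en-12,6-olide | C1C(=O)O[C@H]2[C@H]1[C@H](O)C/C(C)=C\CC[C@@]1(CO[Si](C)(C)C(C)(C)C)O[C@H]21 | intermediate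
21 | (1(10)Z,4S,5R,6S,7S,8R)-15-[(tert-butyldimethylsilyl)oxy]-4,5-epoxy-8-[(triethylsilyl)oxy]germacr-1(10)-en-12,6-olide | C1C(=O)O[C@H]2[C@H]1[C@H](O[Si](CC)(CC)CC)C/C(C)=C\CC[C@@]1(CO[Si](C)(C)C(C)(C)C)O[C@H]21 | intermediate
22 | lithium enolate of 21 (C11=C12–OLi) | C1=C(O[Li])O[C@H]2[C@H]1[C@H](O[Si](CC)(CC)CC)C/C(C)=C\CC[C@@]1(CO[Si](C)(C)C(C)(C)C)O[C@H]21 | intermediate (not isolated)
23 | (1(10)Z,4S,5R,6S,7S,8R,11R)-13-(dimethylamino)-15-[(tert-butyldimethylsilyl)oxy]-4,5-epoxy-8-[(triethylsilyl)oxy]germacr-1(10)-en-12,6-olide (11R drawn as the expected major epimer) | CN(C)C[C@@H]1C(=O)O[C@H]2[C@H]1[C@H](O[Si](CC)(CC)CC)C/C(C)=C\CC[C@@]1(CO[Si](C)(C)C(C)(C)C)O[C@H]21 | intermediate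
24 | N,N,N-trimethylammonium iodide of 23 | C[N+](C)(C)C[C@@H]1C(=O)O[C@H]2[C@H]1[C@H](O[Si](CC)(CC)CC)C/C(C)=C\CC[C@@]1(CO[Si](C)(C)C(C)(C)C)O[C@H]21.[I-] | intermediate (not isolated)
25 | (1(10)Z,4S,5R,6S,7S,8R)-15-[(tert-butyldimethylsilyl)oxy]-4,5-epoxy-8-[(triethylsilyl)oxy]germacra-1(10),11(13)-dien-12,6-olide | C=C1C(=O)O[C@H]2[C@H]1[C@H](O[Si](CC)(CC)CC)C/C(C)=C\CC[C@@]1(CO[Si](C)(C)C(C)(C)C)O[C@H]21 | intermediate
26 | (1(10)Z,4S,5R,6S,7R,8R)-15-[(tert-butyldimethylsilyl)oxy]-4,5-epoxy-8-hydroxygermacra-1(10),11(13)-dien-12,6-olide | C=C1C(=O)O[C@H]2[C@H]1[C@H](O)C/C(C)=C\CC[C@@]1(CO[Si](C)(C)C(C)(C)C)O[C@H]21 | intermediate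
27 | 2-[(tert-butyldimethylsilyl)oxy]acetaldehyde | O=CCO[Si](C)(C)C(C)(C)C | starting material
28 | ethyl 2-(triphenyl-λ5-phosphanylidene)propanoate | CCOC(=O)C(C)=P(c1ccccc1)(c1ccccc1)c1ccccc1 | starting material
29 | ethyl (2E)-4-[(tert-butyldimethylsilyl)oxy]-2-methylbut-2-enoate | CCOC(=O)/C(C)=C/CO[Si](C)(C)C(C)(C)C | intermediate
30 | (2E)-4-[(tert-butyldimethylsilyl)oxy]-2-methylbut-2-enoic acid | OC(=O)/C(C)=C/CO[Si](C)(C)C(C)(C)C | intermediate
31 | (2E)-4-[(tert-butyldimethylsilyl)oxy]-2-methylbut-2-enoic 2,4,6-trichlorobenzoic anhydride | O=C(OC(=O)c1c(Cl)cc(Cl)cc1Cl)/C(C)=C/CO[Si](C)(C)C(C)(C)C | intermediate (not isolated)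
32 | (1(10)Z,4S,5R,6S,7R,8R)-15-[(tert-butyldimethylsilyl)oxy]-4,5-epoxy-12-oxo-germacra-1(10),11(13)-dien-12,6-olid-8-yl (2E)-4-[(tert-butyldimethylsilyl)oxy]-2-methylbut-2-enoate | C=C1C(=O)O[C@H]2[C@H]1[C@H](OC(=O)/C(C)=C/CO[Si](C)(C)C(C)(C)C)C/C(C)=C\CC[C@@]1(CO[Si](C)(C)C(C)(C)C)O[C@H]21 | intermediate
33 | (1(10)Z,4S,5R,6S,7R,8R)-4,5-epoxy-15-hydroxy-12-oxo-germacra-1(10),11(13)-dien-12,6-olid-8-yl (2E)-4-hydroxy-2-methylbut-2-enoate | C=C1C(=O)O[C@H]2[C@H]1[C@H](OC(=O)/C(C)=C/CO)C/C(C)=C\CC[C@@]1(CO)O[C@H]21 | target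

**Count**
Total steps: 20. Longest linear sequence: 17 steps (1–6, 8–16, 19, 20); step 7 and steps 17–18 are side branches.

**Three steps most likely to fail, in route order (step 12 is the most serious)**

Step 8, aldol on the epoxy aldehyde. The α-epoxy stereocentre of 9 probably opposes the auxiliary, and 9 is sensitive. The fallback sets out from 7 and comes back at 16, and it postpones the epoxide. Oxidise 7 with MnO2 in CH2Cl2 to the enal (2Z)-3-{[(tert-butyldimethylsilyl)oxy]methyl}hepta-2,6-dienal F1. Run the same Bu2BOTf/i-Pr2NEt Evans aldol with 13 to give the allylic syn-aldol methyl (3S,4R,5Z)-3-{[(4S)-4-benzyl-2-oxo-1,3-oxazolidin-3-yl]carbonyl}-6-{[(tert-butyldimethylsilyl)oxy]methyl}-4-hydroxydeca-5,9-dienoate F2; the aldehyde now has no α-stereocentre, so control is purely from the auxiliary. Then epoxidise the C6 allylic alcohol with m-CPBA/NaHCO3 at 0 °C. This hydroxyl-directed epoxidation is threo-selective because of A(1,3) strain with the cis CH2OTBS group, and the threo product is aldol adduct 15. PPTS then closes the lactone to 16.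

Step 11, methallylboration. The reagent has to override whatever bias the α-stereocentre at C7 has. The fallback sets out from 18 and comes back at 19. Add the methallyl group without stereocontrol (3-bromo-2-methylprop-1-ene, indium metal, THF/H2O) to give the C8-epimeric alcohols (4R,5S)-5-[(2R,3S)-3-(but-3-en-1-yl)-3-{[(tert-butyldimethylsilyl)oxy]methyl}oxiran-2-yl]-4-[(1RS)-1-hydroxy-3-methylbut-3-en-1-yl]oxolan-2-one F3. Oxidise with Dess–Martin periodinane/NaHCO3 to the β,γ-unsaturated ketone (4S,5S)-5-[(2R,3S)-3-(but-3-en-1-yl)-3-{[(tert-butyldimethylsilyl)oxy]methyl}oxiran-2-yl]-4-(3-methylbut-3-enoyl)oxolan-2-one F4. Reduce at −78 °C with catecholborane and (S)-5,5-diphenyl-2-methyl-3,4-propano-1,3,2-oxazaborolidine (Corey–Bakshi–Shibata reduction, with the ring-bearing C7 side as the large group) to the (8R)-alcohol 19.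

Step 12, ring-closing metathesis to a trisubstituted cyclodecene. Oligomerisation may win over closure onto the 1,1-disubstituted olefin. The fallback sets out from 19 and comes back at 20, and it moves the C8 stereocentre to after ring closure. Oxidise 19 (Dess–Martin periodinane, NaHCO3) to the ketone (4S,5S)-5-[(2R,3S)-3-(but-3-en-1-yl)-3-{[(tert-butyldimethylsilyl)oxy]methyl}oxiran-2-yl]-4-(3-methylbut-3-enoyl)oxolan-2-one F4, in which the sp2 C8 removes one transannular hydrogen from the forming ring. Cyclise with second-generation Hoveyda–Grubbs catalyst and 1,4-benzoquinone (to suppress alkene migration) in dilute toluene to the cyclodecenone (1(10)Z,4S,5R,6S,7S)-15-[(tert-butyldimethylsilyl)oxy]-4,5-epoxy-8-oxogermacr-1(10)-en-12,6-olide F5. Reduce the ketone with the same (S)-oxazaborolidine/catecholborane system to the (8R)-alcohol 20.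

**Further compounds**
F1 | step 8 | (2Z)-3-{[(tert-butyldimethylsilyl)oxy]methyl}hepta-2,6-dienal | O=C/C=C(/CCC=C)CO[Si](C)(C)C(C)(C)C
F2 | step 8 | methyl (3S,4R,5Z)-3-{[(4S)-4-benzyl-2-oxo-1,3-oxazolidin-3-yl]carbonyl}-6-{[(tert-butyldimethylsilyl)oxy]methyl}-4-hydroxydeca-5,9-dienoate | COC(=O)C[C@H](C(=O)N4[C@@H](Cc2ccccc2)COC4=O)[C@H](O)/C=C(/CCC=C)CO[Si](C)(C)C(C)(C)C
F3 | step 11 | (4R,5S)-5-[(2R,3S)-3-(but-3-en-1-yl)-3-{[(tert-butyldimethylsilyl)oxy]methyl}oxiran-2-yl]-4-[(1RS)-1-hydroxy-3-methylbut-3-en-1-yl]oxolan-2-one (C8 epimer mixture) | C1C(=O)O[C@H]([C@H]3O[C@]3(CO[Si](C)(C)C(C)(C)C)CCC=C)[C@H]1C(O)CC(C)=C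
F4 | step 11 | (4S,5S)-5-[(2R,3S)-3-(but-3-en-1-yl)-3-{[(tert-butyldimethylsilyl)oxy]methyl}oxiran-2-yl]-4-(3-methylbut-3-enoyl)oxolan-2-one | C1C(=O)O[C@H]([C@H]3O[C@]3(CO[Si](C)(C)C(C)(C)C)CCC=C)[C@H]1C(=O)CC(C)=C
F5 | step 12 | (1(10)Z,4S,5R,6S,7S)-15-[(tert-butyldimethylsilyl)oxy]-4,5-epoxy-8-oxogermacr-1(10)-en-12,6-olide | C1C(=O)O[C@H]2[C@H]1C(=O)C/C(C)=C\CC[C@@]1(CO[Si](C)(C)C(C)(C)C)O[C@H]21
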